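## Retrosynthetic overview

1. Target ⇒ its tetra-O-benzyl ether ⇒ achiral isoflavone. Hydride goes to C2 and a chiral O-atom donor attacks the resulting C3 enolate in one flask. This mirrors isoflavone reductase followed by the 3-hydroxylase and sets the only stereocentre.
2. Isoflavone ⇒ 2'-hydroxychalcone in one flask. Ring C closes by O1–C2 oxa-Michael addition (chalcone isomerase). Trivalent iodine then drives ring B from C2 to C3, and H3 is lost (isoflavone synthase and dehydratase).
3. Chalcone ⇒ ring A acetophenone + ring B aldehyde (Claisen–Schmidt).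
4. Ring B aldehyde ⇒ 2,3,4-trihydroxybenzaldehyde + prenyl bromide, by 4-O-prenylation, aromatic Claisen shift to C5 (reverse prenyl) and O-methylation.
5. Ring order: rings A and B are bought as arenes. Ring C is the only ring made, first as a flavanone and then re-wired to the isoflavone.

Assumption: the (+)-oxaziridine is taken to give the (3R) alcohol by analogy with 2-substituted 8-alkoxy-1-tetralone and 3-benzyl-5,7-dialkoxychroman-4-one enolates; if the sense proves opposite, the (−)-reagent from (1R)-(−)-camphor-10-sulfonic acid is used in the same way.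

## Route

Step 1
Reactants: 1 2,3,4-trihydroxybenzaldehyde; 2 prenyl bromide (1-bromo-3-methylbut-2-ene)
Product: 3 2,3-dihydroxy-4-[(3-methylbut-2-en-1-yl)oxy]benzaldehyde
Conditions: Li2CO3 (1.2 equiv), DMF, 45 °C
Reagents that add atoms: none
Why: Williamson ether synthesis (SN2) under a weak base: Li2CO3 ionises only the 4-OH, which is para to the formyl group and the most acidic, while the 2-OH is locked in a hydrogen bond to the aldehyde and the 3-OH is not conjugated with it, so the primary allylic bromide is taken up at O4.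

Step 2
Reactants: 3 2,3-dihydroxy-4-[(3-methylbut-2-en-1-yl)oxy]benzaldehyde
Product: 4 2,3-bis(benzyloxy)-4-[(3-methylbut-2-en-1-yl)oxy]benzaldehyde
Conditions: BnBr (2.4 equiv), K2CO3, DMF, 60 °C
Reagents that add atoms: benzyl bromide BrCc1ccccc1
Why: Exhaustive Williamson benzylation masks the catechol with ethers that withstand 190 °C, KOH, sulfonic acid, trivalent iodine and borohydride and that can later be taken off without hydrogen gas, which the vinyl group would not survive.

Step 3
Reactants: 4 2,3-bis(benzyloxy)-4-[(3-methylbut-2-en-1-yl)oxy]benzaldehyde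
Product: 6 2,3-bis(benzyloxy)-4-methoxy-5-(2-methylbut-3-en-2-yl)benzaldehyde, via Claisen phenol 5 (not isolated)
Conditions: NMP, 190 °C (sealed), 2 h; cool to 23 °C; K2CO3, MeI
Reagents that add atoms: iodomethane CI
Why: Aromatic Claisen rearrangement, a suprafacial [3,3]-sigmatropic shift that mirrors the O-prenylation/rearrangement path proposed for reverse prenylation in plants, can deliver the inverted 1,1-dimethylallyl unit only to C5 because C3 is blocked, and Williamson methylation of the crowded phenol 5 in the same flask stops abnormal Claisen and dihydrobenzofuran side reactions and installs the 4'-OMe of the target.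

Step 4
Reactants: 7 2,4,6-trihydroxyacetophenone
Product: 8 1-[2,4-bis(benzyloxy)-6-hydroxyphenyl]ethan-1-one
Conditions: BnBr (2.05 equiv), K2CO3, DMF, 50 °C
Reagents that add atoms: benzyl bromide BrCc1ccccc1
Why: Williamson benzylation with two equivalents stops at the dibenzyl ether because the last ortho OH is strongly hydrogen-bonded to the acetyl group, which leaves exactly the phenol that will later become O1.

Step 5
Reactants: 6 2,3-bis(benzyloxy)-4-methoxy-5-(2-methylbut-3-en-2-yl)benzaldehyde; 8 1-[2,4-bis(benzyloxy)-6-hydroxyphenyl]ethan-1-one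
Product: 9 (E)-1-[2,4-bis(benzyloxy)-6-hydroxyphenyl]-3-[2,3-bis(benzyloxy)-4-methoxy-5-(2-methylbut-3-en-2-yl)phenyl]prop-2-en-1-one
Conditions: KOH (5 equiv), EtOH/THF, 23 °C; aq HCl work-up
Reagents that add atoms: none
Why: Claisen–Schmidt condensation (aldol addition then E1cB loss of water) of the methyl ketone enolate with the non-enolisable aldehyde gives the E-enone under thermodynamic control, that is the C6–C3–C6 chalcone from which all isoflavonoids arise.

Step 6 (key step)
Reactants: 9 (E)-1-[2,4-bis(benzyloxy)-6-hydroxyphenyl]-3-[2,3-bis(benzyloxy)-4-methoxy-5-(2-methylbut-3-en-2-yl)phenyl]prop-2-en-1-one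
Product: 12 5,7-bis(benzyloxy)-3-[2,3-bis(benzyloxy)-4-methoxy-5-(2-methylbut-3-en-2-yl)phenyl]-4H-chromen-4-one, via flavanone 10 (not isolated), via 3-iodanylflavanone 11 (not isolated)
Conditions: p-TsOH·H2O (0.2 equiv), MeCN, 70 °C, 2 h; then PhI(OH)OTs (1.1 equiv, in portions), 70 °C
Reagents that add atoms: none
Why: Proposed new method: acid sets up the chalcone–flavanone equilibrium by 6-endo oxa-Michael addition of the 2'-OH to the beta carbon (the bond made by chalcone isomerase), PhI(OH)OTs attacks the enol of flavanone 10 at C3, and the very electron-rich ring B, anti to the C3–iodine bond of 11, shifts from C2 to C3 through a phenonium ion while PhI leaves and O1 stabilises the C2 cation, which loses H3 to give the isoflavone (the course of isoflavone synthase and its dehydratase); the irreversible oxidation drains the equilibrium, direct attack of the iodane on the chalcone C=C with capture by the 2'-OH would lead to the same 11, the non-nucleophilic solvent suppresses ring contraction by ring A migration, the C2 stereocentre of racemic 10 is erased, and the closest known reaction types are the 2,3-aryl shift of isolated flavanones with PhI(OH)OTs and the oxidative rearrangement of chalcones with Tl(NO3)3 or trivalent iodine.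

Step 7
Reactants: 12 5,7-bis(benzyloxy)-3-[2,3-bis(benzyloxy)-4-methoxy-5-(2-methylbut-3-en-2-yl)phenyl]-4H-chromen-4-one
Product: 14 (3R)-5,7-bis(benzyloxy)-3-[2,3-bis(benzyloxy)-4-methoxy-5-(2-methylbut-3-en-2-yl)phenyl]-3-hydroxychroman-4-one, via lithium enolate 13 (not isolated)
Conditions: LiBH(s-Bu)3 (1.05 equiv), THF, −78 °C, 1 h; then (+)-[(8,8-dimethoxycamphoryl)sulfonyl]oxaziridine (1.5 equiv), −78 to −40 °C; AcOH quench
Reagents that add atoms: (+)-[(8,8-dimethoxycamphoryl)sulfonyl]oxaziridine CC1(C)[C@@H]2CC[C@]13CS(=O)(=O)N4O[C@@]34C2(OC)OC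
Why: Proposed new method: conjugate reduction by a hindered trialkylborohydride puts hydride on the open C2 (attack at C4 is blocked by the peri 5-OBn group and the C3 aryl group) and gives the tetrasubstituted enolate 13 regiospecifically, which is hydroxylated in the same flask by Davis asymmetric enolate oxidation, the camphor-derived reagent delivering oxygen to the enolate face that gives the (3R) tertiary alcohol; both halves are known reaction types and only their union on an isoflavone is new, −78 °C holds back E1cB opening of ring C, and the isolated vinyl group is inert to both reagents.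

Step 8
Reactants: 14 (3R)-5,7-bis(benzyloxy)-3-[2,3-bis(benzyloxy)-4-methoxy-5-(2-methylbut-3-en-2-yl)phenyl]-3-hydroxychroman-4-one
Product: 15 (3R)-3-[2,3-dihydroxy-4-methoxy-5-(2-methylbut-3-en-2-yl)phenyl]-3,5,7-trihydroxychroman-4-one (CNP0205426.1)
Conditions: BCl3 (8 equiv), C6HMe5 (12 equiv), CH2Cl2, −78 °C, 45 min; MeOH/CHCl3 quench, aq work-up
Reagents that add atoms: none
Why: Lewis-acid ether cleavage with a non-basic cation scavenger: BCl3 ionises the four aryl benzyl ethers at −78 °C and pentamethylbenzene traps each benzyl cation by Friedel–Crafts alkylation, conditions that leave the vinyl group and the aryl methyl ether alone, while the tertiary carbinol sits in a boron chelate with the C4 ketone whose ionisation is disfavoured by the adjacent carbonyl, so the (3R) centre is not touched.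

## Compound list

1 | 2,3,4-trihydroxybenzaldehyde | O=Cc1ccc(O)c(O)c1O | starting material
2 | prenyl bromide (1-bromo-3-methylbut-2-ene) | CC(C)=CCBr | starting material
3 | 2,3-dihydroxy-4-[(3-methylbut-2-en-1-yl)oxy]benzaldehyde | O=Cc1ccc(OCC=C(C)C)c(O)c1O | intermediate
4 | 2,3-bis(benzyloxy)-4-[(3-methylbut-2-en-1-yl)oxy]benzaldehyde | O=Cc1ccc(OCC=C(C)C)c(OCc2ccccc2)c1OCc1ccccc1 | intermediate
5 | 2,3-bis(benzyloxy)-4-hydroxy-5-(2-methylbut-3-en-2-yl)benzaldehyde (Claisen phenol, not isolated) | O=Cc1cc(C(C)(C)C=C)c(O)c(OCc2ccccc2)c1OCc1ccccc1 | intermediate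
6 | 2,3-bis(benzyloxy)-4-methoxy-5-(2-methylbut-3-en-2-yl)benzaldehyde | O=Cc1cc(C(C)(C)C=C)c(OC)c(OCc2ccccc2)c1OCc1ccccc1 | intermediate
7 | 2,4,6-trihydroxyacetophenone | CC(=O)c1c(O)cc(O)cc1O | starting material
8 | 1-[2,4-bis(benzyloxy)-6-hydroxyphenyl]ethan-1-one | CC(=O)c1c(O)cc(OCc2ccccc2)cc1OCc1ccccc1 | intermediate
9 | (E)-2'-hydroxychalcone, tetrabenzyl ether | O=C(/C=C/c1cc(C(C)(C)C=C)c(OC)c(OCc2ccccc2)c1OCc1ccccc1)c1c(O)cc(OCc2ccccc2)cc1OCc1ccccc1 | intermediate
10 | racemic 5,7-bis(benzyloxy)-2-[2,3-bis(benzyloxy)-4-methoxy-5-(2-methylbut-3-en-2-yl)phenyl]chroman-4-one (flavanone, not isolated) | O=C1CC(c2cc(C(C)(C)C=C)c(OC)c(OCc3ccccc3)c2OCc2ccccc2)Oc2cc(OCc3ccccc3)cc(OCc3ccccc3)c21 | intermediate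
11 | racemic trans-3-[phenyl(tosyloxy)-λ3-iodanyl] derivative of flavanone 10 (not isolated, drawn without wedges) | O=C1C(I(OS(=O)(=O)c2ccc(C)cc2)c2ccccc2)C(c2cc(C(C)(C)C=C)c(OC)c(OCc3ccccc3)c2OCc2ccccc2)Oc2cc(OCc3ccccc3)cc(OCc3ccccc3)c21 | intermediate
12 | 5,7-bis(benzyloxy)-3-[2,3-bis(benzyloxy)-4-methoxy-5-(2-methylbut-3-en-2-yl)phenyl]-4H-chromen-4-one (isoflavone) | O=c1c(-c2cc(C(C)(C)C=C)c(OC)c(OCc3ccccc3)c2OCc2ccccc2)coc2cc(OCc3ccccc3)cc(OCc3ccccc3)c12 | intermediate
13 | lithium 5,7-bis(benzyloxy)-3-aryl-2H-chromen-4-olate (enolate, not isolated) | [Li+].[O-]C1=C(c2cc(C(C)(C)C=C)c(OC)c(OCc3ccccc3)c2OCc2ccccc2)COc2cc(OCc3ccccc3)cc(OCc3ccccc3)c21 | intermediate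
14 | (3R)-5,7-bis(benzyloxy)-3-[2,3-bis(benzyloxy)-4-methoxy-5-(2-methylbut-3-en-2-yl)phenyl]-3-hydroxychroman-4-one | C=CC(C)(C)c1cc([C@@]2(O)COc3cc(OCc4ccccc4)cc(OCc4ccccc4)c3C2=O)c(OCc2ccccc2)c(OCc2ccccc2)c1OC | intermediate
15 | (3R)-3-[2,3-dihydroxy-4-methoxy-5-(2-methylbut-3-en-2-yl)phenyl]-3,5,7-trihydroxychroman-4-one | C=CC(C)(C)c1cc([C@@]2(O)COc3cc(O)cc(O)c3C2=O)c(O)c(O)c1OC | target

## Step count and risks

Total step count: 8.
Longest linear sequence: 7 (steps 1, 2, 3, 5, 6, 7, 8).

**Step 6.** PhI(OH)OTs may attack the free phenol of 9. It may also attack the vinyl group, which is helped by the neighbouring electron-rich aryl group, or simply dehydrogenate 10 to the flavone. The fallback sets out from 9 and comes back at 12. It uses no electrophilic oxidant. The 2'-OH is benzylated (BnBr, K2CO3, DMF) to the tris(benzyloxy)chalcone F1. Only the enone is then epoxidised, nucleophilically, with H2O2/NaOH (Weitz–Scheffer), which gives the racemic trans-chalcone epoxide F2 and leaves the vinyl group alone. BF3·OEt2 at 0 °C opens the benzylic C–O bond, and a 1,2-aroyl shift gives the alpha-formyl deoxybenzoin F3, which already has the isoflavonoid skeleton. BCl3 (1.1 equiv, −78 °C) removes one of the two equivalent benzyl groups ortho to the ketone by chelation. The freed phenol closes on the aldehyde to the 2-hydroxyisoflavanone F4, which loses water on warming to give 12.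

**Step 7.** Three things can go wrong: 1,2-reduction, opening of ring C from the enolate, or a modest ee with the bulky C3 aryl group. The fallback sets out from 12 and comes back at 14. It replaces the stoichiometric chiral reagent with catalytic asymmetric aerobic hydroxylation. The reduction with LiBH(s-Bu)3 is quenched with acid, and the racemic isoflavanone F5 is isolated. F5 is then stirred under O2 with N-[4-(trifluoromethyl)benzyl]cinchoninium bromide (10 mol %), or its cinchonidinium pseudoenantiomer, whichever gives the R alcohol. The medium is toluene with 50% aq NaOH and P(OEt)3 at 0 °C. The chiral ion pair of the enolate takes up O2 to give the (3R)-hydroperoxide F6, which the phosphite reduces in place to 14. Any ring opening under these conditions is reversible and feeds back into the same enolate.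

**Step 8.** BCl3 may ionise the tertiary benzylic alcohol, leading to loss of water to the isoflavone or to racemisation, or it may nick the 4'-OMe group. The fallback sets out from 12 and comes back at 15. It moves the Lewis-acid step ahead of the stereocentre. The robust isoflavone 12 is debenzylated (BCl3, C6HMe5, −78 °C) to the tetrahydroxyisoflavone F7. This is silylated (TBSOTf, 2,6-lutidine, CH2Cl2) to the tetrakis(TBS) isoflavone F8. The one-flask reduction and hydroxylation of step 7 then gives, through the silylated lithium enolate F9, the (3R)-tetrakis(TBS) carbinol F10. Buffered fluoride (Bu4NF/AcOH, THF, 0 °C) frees the four phenols under near-neutral conditions and gives 15.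

## Further compounds

F1 | step 6 | (E)-1-[2,4,6-tris(benzyloxy)phenyl]-3-[2,3-bis(benzyloxy)-4-methoxy-5-(2-methylbut-3-en-2-yl)phenyl]prop-2-en-1-one | O=C(/C=C/c1cc(C(C)(C)C=C)c(OC)c(OCc2ccccc2)c1OCc1ccccc1)c1c(OCc2ccccc2)cc(OCc2ccccc2)cc1OCc1ccccc1
F2 | step 6 | racemic trans-chalcone epoxide of F1 (one enantiomer drawn) | O=C([C@H]1O[C@@H]1c1cc(C(C)(C)C=C)c(OC)c(OCc2ccccc2)c1OCc1ccccc1)c1c(OCc2ccccc2)cc(OCc2ccccc2)cc1OCc1ccccc1
F3 | step 6 | racemic 2-[2,3-bis(benzyloxy)-4-methoxy-5-(2-methylbut-3-en-2-yl)phenyl]-3-oxo-3-[2,4,6-tris(benzyloxy)phenyl]propanal | O=CC(c1cc(C(C)(C)C=C)c(OC)c(OCc2ccccc2)c1OCc1ccccc1)C(=O)c1c(OCc2ccccc2)cc(OCc2ccccc2)cc1OCc1ccccc1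
F4 | step 6 | racemic 5,7-bis(benzyloxy)-3-aryl-2-hydroxychroman-4-one (2-hydroxyisoflavanone) | O=C1C(c2cc(C(C)(C)C=C)c(OC)c(OCc3ccccc3)c2OCc2ccccc2)C(O)Oc2cc(OCc3ccccc3)cc(OCc3ccccc3)c21
F5 | step 7 | racemic 5,7-bis(benzyloxy)-3-[2,3-bis(benzyloxy)-4-methoxy-5-(2-methylbut-3-en-2-yl)phenyl]chroman-4-one (isoflavanone) | O=C1C(c2cc(C(C)(C)C=C)c(OC)c(OCc3ccccc3)c2OCc2ccccc2)COc2cc(OCc3ccccc3)cc(OCc3ccccc3)c21
F6 | step 7 | (3R)-3-hydroperoxy analogue of 14 | C=CC(C)(C)c1cc([C@@]2(OO)COc3cc(OCc4ccccc4)cc(OCc4ccccc4)c3C2=O)c(OCc2ccccc2)c(OCc2ccccc2)c1OC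
F7 | step 8 | 3-[2,3-dihydroxy-4-methoxy-5-(2-methylbut-3-en-2-yl)phenyl]-5,7-dihydroxy-4H-chromen-4-one | O=c1c(-c2cc(C(C)(C)C=C)c(OC)c(O)c2O)coc2cc(O)cc(O)c12
F8 | step 8 | tetrakis(tert-butyldimethylsilyl) ether of F7 | O=c1c(-c2cc(C(C)(C)C=C)c(OC)c(O[Si](C)(C)C(C)(C)C)c2O[Si](C)(C)C(C)(C)C)coc2cc(O[Si](C)(C)C(C)(C)C)cc(O[Si](C)(C)C(C)(C)C)c12
F9 | step 8 | lithium 2H-chromen-4-olate from F8 | [Li+].[O-]C1=C(c2cc(C(C)(C)C=C)c(OC)c(O[Si](C)(C)C(C)(C)C)c2O[Si](C)(C)C(C)(C)C)COc2cc(O[Si](C)(C)C(C)(C)C)cc(O[Si](C)(C)C(C)(C)C)c21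
F10 | step 8 | (3R)-tetrakis(tert-butyldimethylsilyl) ether of 15 (phenols silylated, 3-OH free) | C=CC(C)(C)c1cc([C@@]2(O)COc3cc(O[Si](C)(C)C(C)(C)C)cc(O[Si](C)(C)C(C)(C)C)c3C2=O)c(O[Si](C)(C)C(C)(C)C)c(O[Si](C)(C)C(C)(C)C)c1OC
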